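**Retrosynthetic overview**

1. The pyran ring is cut last. Target locants are C1, O2, C3, C4, C4a, C5–C8, C8a. The cuts are O2–C3 (oxa-cyclisation onto a C4a propynyl group), C1–C8a (aminomethylenation), C4a–C4 (Sonogashira coupling of a C4a enol triflate) and C5–CH2 (reductive alkylation of a cyclohexane-1,3-dione with the lactone aldehyde).
2. The strategy rests on the α-ketol of the carbocycle: the C6 ketone beside the C7 tertiary carbinol carrying methyl, with the C8 carbinol and the C8a methylene next to it. The C6–C7 bond is cut as an intramolecular crossed benzoin of an aldehyde (C6) onto a methyl ketone (C7).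
3. The keto aldehyde comes from (S)-malic acid, which supplies C7, C8 (the stereocentre), C8a and C4a. A malonate half-ester adds C5 and C6, and MeMgBr adds the C7 methyl.
4. The lactone aldehyde comes from 1-bromo-3,5-dimethoxybenzene and (S)-propylene oxide (lactone C3 stereocentre) by dibromination, carboxylative lactonisation, methylation and formylation.
5. Ring order: carbocycle (step 9), lactone ring (step 14, side branch), pyran ring (step 23).

Key step: step 9

Remark on locants: the isochromen-6-one locants of the target are used for the carbocyclic fragment throughout, and the lactone unit keeps isochroman-1-one locants; "Ar" in names is the (3S)-6,8-bis(methoxymethoxy)-3,5-dimethyl-1-oxoisochroman-7-yl group.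
Remark on the catalyst: the triazolium salt is used as the enantiomer matched to Si-face attack at C7; both antipodes are equally available, and one calibration run settles the choice.

**Route**

Step 1
Reactants: 1 (S)-malic acid
Product: 2 (S)-2-(2,2-dimethyl-5-oxo-1,3-dioxolan-4-yl)acetic acid
Conditions: Me2C(OMe)2, TsOH·H2O (cat.), rt
Reagents that add atoms: 2,2-dimethoxypropane, COC(C)(C)OC
Why: Acid-catalysed acetonide formation ties the α-hydroxy acid into the five-membered dioxolanone and leaves the C4 acid free, with no bond to the stereocentre broken.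

Step 2
Reactants: 2 (S)-2-(2,2-dimethyl-5-oxo-1,3-dioxolan-4-yl)acetic acid; 3 potassium mono-tert-butyl malonate
Product: 5 tert-butyl 4-[(4S)-2,2-dimethyl-5-oxo-1,3-dioxolan-4-yl]-3-oxobutanoate, via acyl imidazolide 4 (not isolated)
Conditions: CDI, THF, rt; then 3, MgCl2, Et3N, MeCN/THF, rt; aq. citric acid
Reagents that add atoms: none
Why: Masamune–Brooks homologation, in which the magnesium malonate is C-acylated by the imidazolide and then loses CO2, runs near neutrality and should spare the dioxolanone and its enolisable stereocentre.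

Step 3
Reactants: 5 tert-butyl 4-[(4S)-2,2-dimethyl-5-oxo-1,3-dioxolan-4-yl]-3-oxobutanoate
Product: 6 tert-butyl 2-(2-{[(4S)-2,2-dimethyl-5-oxo-1,3-dioxolan-4-yl]methyl}-1,3-dioxolan-2-yl)acetate
Conditions: Me3SiOCH2CH2OSiMe3, Me3SiOTf (5 mol %), CH2Cl2, −78 → −20 °C
Reagents that add atoms: 1,2-bis(trimethylsilyloxy)ethane, C[Si](C)(C)OCCO[Si](C)(C)C
Why: Aprotic silyl-triflate-catalysed ketalisation masks the future C4a ketone as its ethylene ketal, driven by hexamethyldisiloxane formation, under conditions that should neither open the dioxolanone nor cleave the tert-butyl ester.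

Step 4
Reactants: 6 tert-butyl 2-(2-{[(4S)-2,2-dimethyl-5-oxo-1,3-dioxolan-4-yl]methyl}-1,3-dioxolan-2-yl)acetate
Product: 7 tert-butyl 2-(2-{(2S)-2-hydroxy-3-[methoxy(methyl)amino]-3-oxopropyl}-1,3-dioxolan-2-yl)acetate
Conditions: MeNH(OMe)·HCl, i-PrMgCl, THF, −20 → 0 °C
Reagents that add atoms: N,O-dimethylhydroxylamine hydrochloride, CNOC.Cl
Why: Aminolysis of the activated dioxolanone carbonyl by the magnesium amide (Weinreb amide formation) releases acetone and the free C8 hydroxyl, while the hindered tert-butyl ester should not react.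

Step 5
Reactants: 7 tert-butyl 2-(2-{(2S)-2-hydroxy-3-[methoxy(methyl)amino]-3-oxopropyl}-1,3-dioxolan-2-yl)acetate
Product: 8 tert-butyl 2-(2-{(2S)-2-(tert-butyldimethylsilyloxy)-3-[methoxy(methyl)amino]-3-oxopropyl}-1,3-dioxolan-2-yl)acetate
Conditions: TBSCl, imidazole, DMF, rt
Reagents that add atoms: tert-butyldimethylsilyl chloride, CC(C)(C)[Si](C)(C)Cl
Why: Imidazole-promoted silyl ether formation protects the C8 hydroxyl as the bulky ether that later biases the ring closure, with the configuration unchanged.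

Step 6
Reactants: 8 tert-butyl 2-(2-{(2S)-2-(tert-butyldimethylsilyloxy)-3-[methoxy(methyl)amino]-3-oxopropyl}-1,3-dioxolan-2-yl)acetate
Product: 9 tert-butyl 2-{2-[(2S)-2-(tert-butyldimethylsilyloxy)-3-oxobutyl]-1,3-dioxolan-2-yl}acetate
Conditions: MeMgBr, THF, −20 → 0 °C; aq. NH4Cl
Reagents that add atoms: methylmagnesium bromide, C[Mg]Br
Why: Weinreb ketone synthesis stops at the chelated tetrahedral adduct, so the methyl ketone (C7 with its methyl) forms without over-addition or enolisation at C8, and the tert-butyl ester is too hindered to add the Grignard reagent at this temperature.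

Step 7
Reactants: 9 tert-butyl 2-{2-[(2S)-2-(tert-butyldimethylsilyloxy)-3-oxobutyl]-1,3-dioxolan-2-yl}acetate
Product: 10 (3S)-3-(tert-butyldimethylsilyloxy)-4-[2-(2-hydroxyethyl)-1,3-dioxolan-2-yl]butan-2-ol (both C2 epimers)
Conditions: i-Bu2AlH (excess), CH2Cl2, −78 → 0 °C; aq. Rochelle salt
Reagents that add atoms: none
Why: Hydride reduction of both ester and ketone sidesteps the unselective reduction of an ester beside a ketone, and the new carbinol centre, formed as a mixture, is erased in step 8.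

Step 8
Reactants: 10 (3S)-3-(tert-butyldimethylsilyloxy)-4-[2-(2-hydroxyethyl)-1,3-dioxolan-2-yl]butan-2-ol
Product: 11 2-{2-[(2S)-2-(tert-butyldimethylsilyloxy)-3-oxobutyl]-1,3-dioxolan-2-yl}acetaldehyde
Conditions: Dess–Martin periodinane, pyridine, CH2Cl2, 0 °C → rt
Reagents that add atoms: none
Why: Dess–Martin oxidation of the primary and the secondary alcohol in one operation gives the aldehyde and the methyl ketone under buffered, non-basic conditions that should neither epimerise C8 nor open the β-ketal.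

Step 9
Reactants: 11 2-{2-[(2S)-2-(tert-butyldimethylsilyloxy)-3-oxobutyl]-1,3-dioxolan-2-yl}acetaldehyde
Product: 12 (8R,9S)-9-(tert-butyldimethylsilyloxy)-8-hydroxy-8-methyl-1,4-dioxaspiro[4.5]decan-7-one
Conditions: cis-2-(pentafluorophenyl)-5a,10b-dihydro-4H,6H-indeno[2,1-b][1,2,4]triazolo[4,3-d][1,4]oxazin-2-ium tetrafluoroborate (10 mol %, the enantiomer that furnishes the R tertiary carbinol), Et3N (20 mol %), toluene, rt
Reagents that add atoms: none
Why: The triazolylidene freed by the amine adds to the C6 aldehyde, a proton shift gives the Breslow enaminol, and its nucleophilic C6 attacks the C7 ketone; proton transfer and loss of the carbene leave the C6 ketone beside the new C7 carbinol (intramolecular crossed benzoin reaction). The closest known reaction type is the carbene-catalysed aldehyde–ketone benzoin cyclisation of keto aldehydes to six-membered tertiary α-ketols with chiral bicyclic triazolium salts. The carbocycle closes in the 6-exo-trig mode. C7 is set by attack on the Si face of the ketone, chosen by the chiral carbene and supported by a chair-like closure in which the C8 silyloxy group lies equatorial, anti to the forming bond and clear of the axial ketal oxygen at C4a, so that the C7 hydroxyl ends trans to the C8 oxygen (7R). The step needs the aldehyde as donor and the ketone as acceptor: only the aldehyde can form the enaminol, the α-silyloxy methyl ketone is an activated acceptor placed for a six-membered closure, and the weak amine base should leave the C8 centre, the aldehyde α-position and the β-ketal untouched.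

Step 10
Reactants: 12 (8R,9S)-9-(tert-butyldimethylsilyloxy)-8-hydroxy-8-methyl-1,4-dioxaspiro[4.5]decan-7-one
Product: 13 (4R,5S)-5-(tert-butyldimethylsilyloxy)-4-hydroxy-4-methylcyclohexane-1,3-dione
Conditions: TsOH·H2O (cat.), acetone/H2O, rt → 40 °C
Reagents that add atoms: water, O
Why: Acid-catalysed ketal hydrolysis is driven by formation of the enolised 1,3-dione, the secondary silyl ether should survive the dilute acid, and neither C7 (quaternary) nor C8 (not α to a carbonyl) can epimerise.

Step 11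
Reactants: 13 (4R,5S)-5-(tert-butyldimethylsilyloxy)-4-hydroxy-4-methylcyclohexane-1,3-dione
Product: 15 (4R,5S)-5-(tert-butyldimethylsilyloxy)-4-methyl-4-(triethylsilyloxy)cyclohexane-1,3-dione, via bis-silyl enol ether 14 (not isolated)
Conditions: Et3SiOTf (2.5 equiv), 2,6-lutidine, CH2Cl2, −78 → 0 °C; then H2O/THF, rt
Reagents that add atoms: triethylsilyl trifluoromethanesulfonate, CC[Si](CC)(CC)OS(=O)(=O)C(F)(F)F
Why: Silyl triflate silylation covers the tertiary C7 hydroxyl, and the enol oxygen that is silylated as well forms a vinylogous silyl ester that water cleaves on work-up while the tertiary ether stays.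

Step 12
Reactants: 16 1-bromo-3,5-dimethoxybenzene; 17 (S)-propylene oxide
Product: 19 (S)-1-(3,5-dimethoxyphenyl)propan-2-ol, via arylmagnesium bromide 18 (not isolated)
Conditions: Mg, THF; then CuI (10 mol %), 17, −30 → 0 °C; aq. NH4Cl
Reagents that add atoms: none
Why: Copper-catalysed epoxide opening by the aryl Grignard reagent occurs at the unsubstituted carbon (SN2), so the stereocentre of (S)-propylene oxide is carried over unchanged as the (S)-carbinol.

Step 13
Reactants: 19 (S)-1-(3,5-dimethoxyphenyl)propan-2-ol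
Product: 20 (S)-1-(2,6-dibromo-3,5-dimethoxyphenyl)propan-2-ol
Conditions: NBS (2.05 equiv), MeCN, 0 °C → rt
Reagents that add atoms: N-bromosuccinimide, O=C1CCC(=O)N1Br
Why: Electrophilic aromatic bromination should go twice para to a methoxy group, at the two equivalent positions flanking the side chain, because the position between the two methoxy groups is the most shielded.

Step 14
Reactants: 20 (S)-1-(2,6-dibromo-3,5-dimethoxyphenyl)propan-2-ol
Product: 23 (S)-5-bromo-6,8-dimethoxy-3-methylisochroman-1-one, via dilithio species 21 (not isolated), via hydroxy acid 22 (not isolated)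
Conditions: n-BuLi (2.1 equiv), THF, −78 °C; CO2; aq. HCl; TsOH (cat.), toluene, 60 °C
Reagents that add atoms: carbon dioxide, O=C=O
Why: Deprotonation of the hydroxyl and one bromine–lithium exchange (the two bromines are equivalent) give an aryllithium that is carboxylated, and acid closes the δ-lactone by esterification at the acyl carbon, so the carbinol configuration is retained.

Step 15
Reactants: 23 (S)-5-bromo-6,8-dimethoxy-3-methylisochroman-1-one
Product: 24 (S)-6,8-dimethoxy-3,5-dimethylisochroman-1-one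
Conditions: trimethylboroxine, Pd(dppf)Cl2 (5 mol %), K2CO3, 1,4-dioxane, 100 °C
Reagents that add atoms: trimethylboroxine, CB1OB(C)OB(C)O1
Why: Suzuki–Miyaura coupling replaces the remaining aryl bromide by methyl through oxidative addition to zerovalent palladium and transmetalation from the boroxine.

Step 16
Reactants: 24 (S)-6,8-dimethoxy-3,5-dimethylisochroman-1-one
Product: 25 (S)-6,8-dihydroxy-3,5-dimethylisochroman-1-one
Conditions: BBr3, CH2Cl2, −78 → 0 °C; H2O
Reagents that add atoms: none
Why: Lewis-acid ether cleavage by BBr3 (bromide attack on the O-methyl carbon of the boron-bound ether) frees both phenols and leaves the lactone and its stereocentre alone.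

Step 17
Reactants: 25 (S)-6,8-dihydroxy-3,5-dimethylisochroman-1-one
Product: 26 (S)-6,8-dihydroxy-3,5-dimethyl-1-oxoisochromane-7-carbaldehyde
Conditions: TiCl4, Cl2CHOMe, CH2Cl2, 0 °C; aq. HCl
Reagents that add atoms: dichloromethyl methyl ether, COC(Cl)Cl; water, O
Why: Rieche formylation of the titanium phenoxide attacks the only unsubstituted ring position, C7 of the lactone unit, which lies ortho to both hydroxyls.

Step 18
Reactants: 26 (S)-6,8-dihydroxy-3,5-dimethyl-1-oxoisochromane-7-carbaldehyde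
Product: 27 (S)-6,8-bis(methoxymethoxy)-3,5-dimethyl-1-oxoisochromane-7-carbaldehyde
Conditions: NaH, MOMCl, DMF, 0 °C → rt
Reagents that add atoms: chloromethyl methyl ether, COCCl
Why: Williamson-type O-alkylation of the two phenoxides masks the phenols as acetals that withstand base, amines and palladium and are cleaved by acid at the end.

Step 19
Reactants: 15 (4R,5S)-5-(tert-butyldimethylsilyloxy)-4-methyl-4-(triethylsilyloxy)cyclohexane-1,3-dione; 27 (S)-6,8-bis(methoxymethoxy)-3,5-dimethyl-1-oxoisochromane-7-carbaldehyde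
Product: 29 (4R,5S)-2-(ArCH2)-5-(tert-butyldimethylsilyloxy)-4-methyl-4-(triethylsilyloxy)cyclohexane-1,3-dione (enolised), via arylidene dione 28 (not isolated)
Conditions: L-proline (20 mol %), Hantzsch ester, CH2Cl2, rt
Reagents that add atoms: none
Why: Organocatalytic three-component reductive alkylation (proline-catalysed Knoevenagel condensation, then transfer hydrogenation of the arylidene dione by the Hantzsch ester) attaches the benzyl group at C5 without O-alkylation, and C5 is enolised and is not a stereocentre in the target.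

Step 20
Reactants: 29 (4R,5S)-2-(ArCH2)-5-(tert-butyldimethylsilyloxy)-4-methyl-4-(triethylsilyloxy)cyclohexane-1,3-dione
Product: 30 (4R,5S)-2-(ArCH2)-5-(tert-butyldimethylsilyloxy)-4-methyl-3-oxo-4-(triethylsilyloxy)cyclohex-1-en-1-yl trifluoromethanesulfonate
Conditions: Tf2O, pyridine, CH2Cl2, −78 → 0 °C
Reagents that add atoms: trifluoromethanesulfonic anhydride, O=S(=O)(OS(=O)(=O)C(F)(F)F)C(F)(F)F
Why: Enol triflate formation should occur at the C4a oxygen, remote from the fully substituted C7 whose triethylsilyloxy group shields the C6 oxygen.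

Step 21
Reactants: 30 (4R,5S)-2-(ArCH2)-5-(tert-butyldimethylsilyloxy)-4-methyl-3-oxo-4-(triethylsilyloxy)cyclohex-1-en-1-yl trifluoromethanesulfonate; 31 propyne
Product: 32 (5S,6R)-2-(ArCH2)-5-(tert-butyldimethylsilyloxy)-6-methyl-3-(prop-1-yn-1-yl)-6-(triethylsilyloxy)cyclohex-2-en-1-one
Conditions: 31 (THF solution, excess), PdCl2(PPh3)2 (5 mol %), CuI (10 mol %), Et3N, THF, rt
Reagents that add atoms: none
Why: Sonogashira coupling joins C4a to C4, since the electron-poor β-triflyloxy enone adds readily to zerovalent palladium and is then coupled with the copper acetylide of propyne.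

Step 22
Reactants: 32 (5S,6R)-2-(ArCH2)-5-(tert-butyldimethylsilyloxy)-6-methyl-3-(prop-1-yn-1-yl)-6-(triethylsilyloxy)cyclohex-2-en-1-one
Product: 33 (5S,6R)-2-(ArCH2)-5-(tert-butyldimethylsilyloxy)-4-[(dimethylamino)methylidene]-6-methyl-3-(prop-1-yn-1-yl)-6-(triethylsilyloxy)cyclohex-2-en-1-one
Conditions: t-BuOCH(NMe2)2, toluene, 70 °C
Reagents that add atoms: tert-butoxybis(dimethylamino)methane, CN(C)C(OC(C)(C)C)N(C)C
Why: Vinylogous aminomethylenation with the aminal ester places C1 on C8a as a push–pull enamine, because the released tert-butoxide deprotonates C8a, the only enolisable position (C7 is quaternary), and the extended enolate condenses with the formamidinium ion.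

Step 23
Reactants: 33 (5S,6R)-2-(ArCH2)-5-(tert-butyldimethylsilyloxy)-4-[(dimethylamino)methylidene]-6-methyl-3-(prop-1-yn-1-yl)-6-(triethylsilyloxy)cyclohex-2-en-1-one
Product: 35 (7R,8S)-5-(ArCH2)-8-(tert-butyldimethylsilyloxy)-3,7-dimethyl-7-(triethylsilyloxy)-7,8-dihydro-6H-isochromen-6-one, via hydroxymethylene enynone 34 (not isolated)
Conditions: AcOH/H2O/THF, rt; then AgOTf (5 mol %), CH2Cl2, rt
Reagents that add atoms: water, O
Why: Mild hydrolysis of the vinylogous amide gives the C1 hydroxymethylene compound, whose oxygen then adds to the distal alkyne carbon C3 under silver catalysis (6-endo-dig oxa-cyclisation, also the 1,6-conjugate mode of the ynenone) to close the pyran ring.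

Step 24
Reactants: 35 (7R,8S)-5-(ArCH2)-8-(tert-butyldimethylsilyloxy)-3,7-dimethyl-7-(triethylsilyloxy)-7,8-dihydro-6H-isochromen-6-one
Product: 36 (7R,8S)-5-{[(3S)-6,8-dihydroxy-3,5-dimethyl-1-oxoisochroman-7-yl]methyl}-7,8-dihydroxy-3,7-dimethyl-7,8-dihydro-6H-isochromen-6-one (target)
Conditions: TFA/H2O (9:1), CH2Cl2, 0 °C → rt
Reagents that add atoms: none
Why: Acid-catalysed cleavage of the two methoxymethyl acetals and the two silyl ethers frees the phenols and the diol in one operation, and since the pyranylidene ketone is only protonated reversibly at O6, ionisation at C8 is disfavoured and C7 and C8 should keep their configuration.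

**Compound list**

1 | (S)-malic acid | O[C@@H](CC(=O)O)C(=O)O | starting material
2 | (S)-2-(2,2-dimethyl-5-oxo-1,3-dioxolan-4-yl)acetic acid | CC1(C)O[C@@H](CC(=O)O)C(=O)O1 | intermediate
3 | potassium mono-tert-butyl malonate | CC(C)(C)OC(=O)CC(=O)[O-].[K+] | starting material
4 | acyl imidazolide of 2 | CC1(C)O[C@@H](CC(=O)n2ccnc2)C(=O)O1 | intermediate (not isolated)
5 | tert-butyl 4-[(4S)-2,2-dimethyl-5-oxo-1,3-dioxolan-4-yl]-3-oxobutanoate | CC1(C)O[C@@H](CC(=O)CC(=O)OC(C)(C)C)C(=O)O1 | intermediate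
6 | tert-butyl 2-(2-{[(4S)-2,2-dimethyl-5-oxo-1,3-dioxolan-4-yl]methyl}-1,3-dioxolan-2-yl)acetate | CC1(C)O[C@@H](CC2(CC(=O)OC(C)(C)C)OCCO2)C(=O)O1 | intermediate
7 | tert-butyl 2-(2-{(2S)-2-hydroxy-3-[methoxy(methyl)amino]-3-oxopropyl}-1,3-dioxolan-2-yl)acetate | CON(C)C(=O)[C@@H](O)CC1(CC(=O)OC(C)(C)C)OCCO1 | intermediate
8 | tert-butyl 2-(2-{(2S)-2-(tert-butyldimethylsilyloxy)-3-[methoxy(methyl)amino]-3-oxopropyl}-1,3-dioxolan-2-yl)acetate | CON(C)C(=O)[C@@H](O[Si](C)(C)C(C)(C)C)CC1(CC(=O)OC(C)(C)C)OCCO1 | intermediate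
9 | tert-butyl 2-{2-[(2S)-2-(tert-butyldimethylsilyloxy)-3-oxobutyl]-1,3-dioxolan-2-yl}acetate | CC(=O)[C@@H](O[Si](C)(C)C(C)(C)C)CC1(CC(=O)OC(C)(C)C)OCCO1 | intermediate
10 | (3S)-3-(tert-butyldimethylsilyloxy)-4-[2-(2-hydroxyethyl)-1,3-dioxolan-2-yl]butan-2-ol, both C2 epimers | CC(O)[C@@H](O[Si](C)(C)C(C)(C)C)CC1(CCO)OCCO1 | intermediate
11 | 2-{2-[(2S)-2-(tert-butyldimethylsilyloxy)-3-oxobutyl]-1,3-dioxolan-2-yl}acetaldehyde | CC(=O)[C@@H](O[Si](C)(C)C(C)(C)C)CC1(CC=O)OCCO1 | intermediate (key-step precursor)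
12 | (8R,9S)-9-(tert-butyldimethylsilyloxy)-8-hydroxy-8-methyl-1,4-dioxaspiro[4.5]decan-7-one | C[C@]1(O)C(=O)CC2(OCCO2)C[C@@H]1O[Si](C)(C)C(C)(C)C | intermediate (key-step product)
13 | (4R,5S)-5-(tert-butyldimethylsilyloxy)-4-hydroxy-4-methylcyclohexane-1,3-dione | C[C@]1(O)C(=O)CC(=O)C[C@@H]1O[Si](C)(C)C(C)(C)C | intermediate
14 | (5S,6R)-5-(tert-butyldimethylsilyloxy)-6-methyl-3,6-bis(triethylsilyloxy)cyclohex-2-en-1-one | C[C@]1(O[Si](CC)(CC)CC)C(=O)C=C(O[Si](CC)(CC)CC)C[C@@H]1O[Si](C)(C)C(C)(C)C | intermediate (not isolated)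
15 | (4R,5S)-5-(tert-butyldimethylsilyloxy)-4-methyl-4-(triethylsilyloxy)cyclohexane-1,3-dione | C[C@]1(O[Si](CC)(CC)CC)C(=O)CC(=O)C[C@@H]1O[Si](C)(C)C(C)(C)C | intermediate
16 | 1-bromo-3,5-dimethoxybenzene | COc1cc(Br)cc(OC)c1 | starting material
17 | (S)-propylene oxide | C[C@H]1CO1 | starting material
18 | (3,5-dimethoxyphenyl)magnesium bromide | COc1cc([Mg]Br)cc(OC)c1 | intermediate (not isolated)
19 | (S)-1-(3,5-dimethoxyphenyl)propan-2-ol | C[C@H](O)Cc1cc(OC)cc(OC)c1 | intermediate
20 | (S)-1-(2,6-dibromo-3,5-dimethoxyphenyl)propan-2-ol | C[C@H](O)Cc1c(Br)c(OC)cc(OC)c1Br | intermediate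
21 | lithium (S)-1-(2-bromo-6-lithio-3,5-dimethoxyphenyl)propan-2-olate | C[C@H](O[Li])Cc1c([Li])c(OC)cc(OC)c1Br | intermediate (not isolated)
22 | 3-bromo-2-[(2S)-2-hydroxypropyl]-4,6-dimethoxybenzoic acid | C[C@H](O)Cc1c(C(=O)O)c(OC)cc(OC)c1Br | intermediate (not isolated)
23 | (S)-5-bromo-6,8-dimethoxy-3-methylisochroman-1-one | C[C@H]1Cc2c(Br)c(OC)cc(OC)c2C(=O)O1 | intermediate
24 | (S)-6,8-dimethoxy-3,5-dimethylisochroman-1-one | C[C@H]1Cc2c(C)c(OC)cc(OC)c2C(=O)O1 | intermediate
25 | (S)-6,8-dihydroxy-3,5-dimethylisochroman-1-one | C[C@H]1Cc2c(C)c(O)cc(O)c2C(=O)O1 | intermediate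
26 | (S)-6,8-dihydroxy-3,5-dimethyl-1-oxoisochromane-7-carbaldehyde | C[C@H]1Cc2c(C)c(O)c(C=O)c(O)c2C(=O)O1 | intermediate
27 | (S)-6,8-bis(methoxymethoxy)-3,5-dimethyl-1-oxoisochromane-7-carbaldehyde | C[C@H]1Cc2c(C)c(OCOC)c(C=O)c(OCOC)c2C(=O)O1 | intermediate
28 | (4R,5S)-2-(Ar-methylidene)-5-(tert-butyldimethylsilyloxy)-4-methyl-4-(triethylsilyloxy)cyclohexane-1,3-dione | C[C@]1(O[Si](CC)(CC)CC)C(=O)C(=Cc2c(OCOC)c(C)c3c(c2OCOC)C(=O)O[C@@H](C)C3)C(=O)C[C@@H]1O[Si](C)(C)C(C)(C)C | intermediate (not isolated)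
29 | (4R,5S)-2-{[(3S)-6,8-bis(methoxymethoxy)-3,5-dimethyl-1-oxoisochroman-7-yl]methyl}-5-(tert-butyldimethylsilyloxy)-4-methyl-4-(triethylsilyloxy)cyclohexane-1,3-dione (enolised) | C[C@]1(O[Si](CC)(CC)CC)C(=O)C(Cc2c(OCOC)c(C)c3c(c2OCOC)C(=O)O[C@@H](C)C3)C(=O)C[C@@H]1O[Si](C)(C)C(C)(C)C | intermediate
30 | (4R,5S)-2-(ArCH2)-5-(tert-butyldimethylsilyloxy)-4-methyl-3-oxo-4-(triethylsilyloxy)cyclohex-1-en-1-yl trifluoromethanesulfonate | C[C@]1(O[Si](CC)(CC)CC)C(=O)C(Cc2c(OCOC)c(C)c3c(c2OCOC)C(=O)O[C@@H](C)C3)=C(OS(=O)(=O)C(F)(F)F)C[C@@H]1O[Si](C)(C)C(C)(C)C | intermediate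
31 | propyne | CC#C | starting material
32 | (5S,6R)-2-(ArCH2)-5-(tert-butyldimethylsilyloxy)-6-methyl-3-(prop-1-yn-1-yl)-6-(triethylsilyloxy)cyclohex-2-en-1-one | C[C@]1(O[Si](CC)(CC)CC)C(=O)C(Cc2c(OCOC)c(C)c3c(c2OCOC)C(=O)O[C@@H](C)C3)=C(C#CC)C[C@@H]1O[Si](C)(C)C(C)(C)C | intermediate
33 | (5S,6R)-2-(ArCH2)-5-(tert-butyldimethylsilyloxy)-4-[(dimethylamino)methylidene]-6-methyl-3-(prop-1-yn-1-yl)-6-(triethylsilyloxy)cyclohex-2-en-1-one | C[C@]1(O[Si](CC)(CC)CC)C(=O)C(Cc2c(OCOC)c(C)c3c(c2OCOC)C(=O)O[C@@H](C)C3)=C(C#CC)C(=CN(C)C)[C@@H]1O[Si](C)(C)C(C)(C)C | intermediate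
34 | (5S,6R)-2-(ArCH2)-5-(tert-butyldimethylsilyloxy)-4-(hydroxymethylidene)-6-methyl-3-(prop-1-yn-1-yl)-6-(triethylsilyloxy)cyclohex-2-en-1-one | C[C@]1(O[Si](CC)(CC)CC)C(=O)C(Cc2c(OCOC)c(C)c3c(c2OCOC)C(=O)O[C@@H](C)C3)=C(C#CC)C(=CO)[C@@H]1O[Si](C)(C)C(C)(C)C | intermediate (not isolated)
35 | (7R,8S)-5-{[(3S)-6,8-bis(methoxymethoxy)-3,5-dimethyl-1-oxoisochroman-7-yl]methyl}-8-(tert-butyldimethylsilyloxy)-3,7-dimethyl-7-(triethylsilyloxy)-7,8-dihydro-6H-isochromen-6-one | CC1=CC2=C(Cc3c(OCOC)c(C)c4c(c3OCOC)C(=O)O[C@@H](C)C4)C(=O)[C@](C)(O[Si](CC)(CC)CC)[C@@H](O[Si](C)(C)C(C)(C)C)C2=CO1 | intermediate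
36 | (7R,8S)-5-{[(3S)-6,8-dihydroxy-3,5-dimethyl-1-oxoisochroman-7-yl]methyl}-7,8-dihydroxy-3,7-dimethyl-7,8-dihydro-6H-isochromen-6-one | CC1=CC2=C(Cc3c(O)c(C)c4c(c3O)C(=O)O[C@@H](C)C4)C(=O)[C@](C)(O)[C@@H](O)C2=CO1 | target

**Step count**

Total: 24 steps. Longest linear sequence: 17 steps (steps 1–11, then 19–24); the lactone branch (steps 12–18) joins at step 19.

**Steps most likely to fail**

1. Step 9 (carbene-catalysed benzoin closure). The carbene turnover may be outrun by base-mediated aldol closure of the aldehyde enolate onto C7 or by β-elimination that opens the C4a ketal, and the facial selectivity at C7 may be low. Fallback: from 11, a reductive ketyl–carbonyl (pinacol) cyclisation with SmI2 in THF/t-BuOH at −78 °C should form the same C6–C7 bond and give 9-(tert-butyldimethylsilyloxy)-8-methyl-1,4-dioxaspiro[4.5]decane-7,8-diol F1. It is expected as the cis-diol with the C7 hydroxyl trans to the C8 silyloxy group, because the ketyl adds anti to the neighbouring oxygen substituent. Oxidation of the secondary C6 hydroxyl of F1 alone (SO3·pyridine, DMSO, i-Pr2NEt; the tertiary hydroxyl is inert) comes back to the route at 12.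

2. Step 22 (aminomethylenation at C8a). The extended enolate may expel the C8 silyloxy group by vinylogous β-elimination at 70 °C, and the liberated dimethylamine may add to the ynenone. Fallback: from 32, LiN(SiMe3)2 is added to a mixture of 32 and Me3SiCl in THF at −78 °C, so that the enolate is trapped as it forms, to give the trimethylsilyl dienol ether F2. F2 is formylated at its terminal carbon C8a by (chloromethylene)dimethyliminium chloride (2,6-lutidine, CH2Cl2, −40 → 0 °C; aq. NaHCO3), the known terminal formylation of dienol ethers by the Vilsmeier salt. This returns to the route at enaminone 33.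

3. Step 19 (reductive alkylation). Knoevenagel condensation of the doubly ortho-substituted, electron-rich aldehyde may be slow, and the arylidene dione may be captured by a second molecule of dione before hydride transfer. Fallback: from 27, NaBH4 (MeOH/THF, 0 °C) gives (S)-7-(hydroxymethyl)-6,8-bis(methoxymethoxy)-3,5-dimethylisochroman-1-one F3, and CBr4/PPh3 (CH2Cl2, 0 °C) converts it into (S)-7-(bromomethyl)-6,8-bis(methoxymethoxy)-3,5-dimethylisochroman-1-one F4. C-alkylation of the enolate of 15 with F4 (K2CO3, H2O/toluene, Bu4NBr cat., rt) returns to the route at 29.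

Further compounds
F1 | step 9 | 9-(tert-butyldimethylsilyloxy)-8-methyl-1,4-dioxaspiro[4.5]decane-7,8-diol, cis-diol with the tertiary hydroxyl trans to the silyloxy group | C[C@]1(O)[C@@H](O)CC2(OCCO2)C[C@@H]1O[Si](C)(C)C(C)(C)C
F2 | step 22 | trimethylsilyl dienol ether of 32 (C6 silyloxy, C5=C6 and C4a=C8a double bonds) | C[C@]1(O[Si](CC)(CC)CC)C(O[Si](C)(C)C)=C(Cc2c(OCOC)c(C)c3c(c2OCOC)C(=O)O[C@@H](C)C3)C(C#CC)=C[C@@H]1O[Si](C)(C)C(C)(C)C
F3 | step 19 | (S)-7-(hydroxymethyl)-6,8-bis(methoxymethoxy)-3,5-dimethylisochroman-1-one | C[C@H]1Cc2c(C)c(OCOC)c(CO)c(OCOC)c2C(=O)O1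
F4 | step 19 | (S)-7-(bromomethyl)-6,8-bis(methoxymethoxy)-3,5-dimethylisochroman-1-one | C[C@H]1Cc2c(C)c(OCOC)c(CBr)c(OCOC)c2C(=O)O1
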